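**Strategy.** The route rests on disconnecting the C1–C2 bond of the 3(2H)-furanone (C1 ketone carbon, C2 vinylic CH, C3 enol-ether carbon, C10 the oxygenated quaternary carbon), a bond common to the furanone ring and the ten-membered carbocycle. The key step is a thioester Eschenmoser sulfide contraction: an eleven-membered thiolactone, C1(=O)–S–C2H2–C3(=O), closed beforehand by S-alkylation, loses its sulfur, so that the new C1–C2 bond closes the ten-membered ring as a 1,3-diketone, which the C10 hydroxyl dehydrates to the furanone in the same operation. It exploits the 1,3-dioxygenation C1/C3 of the furanone ring. The precursor already carries the trans-methylenelactone, the epoxyangelate and all stereocentres.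

Key step: step 20

Remark on locants: the skeleton carbons keep one set of locants in all intermediates: C1–C3 as above, C4 (methyl C15)=C5 the Z-alkene, C6 the acyloxy carbon, C7 and C8 the lactone ring-fusion carbons (C8 bears the lactone oxygen), C9 the CH2, C10 (methyl C14), C11=C13 the exocyclic methylene, C12 the lactone carbonyl.

Assumption: in steps 10 and 14 the ligand enantiomer is the one that directs attack to the Re face of the aldehyde; for step 10 this is taken to be (R,R)-ProPhenol.

Step 1
Reactants: 1 angelic acid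
Product: 2 (Z)-2-methylbut-2-en-1-ol
Conditions: LiAlH4, Et2O, 0 °C → rt
Reagents that add atoms: none
Why: Hydride reduction of the carboxylic acid should give the allylic alcohol without touching the trisubstituted Z-alkene.

Step 2
Reactants: 2 (Z)-2-methylbut-2-en-1-ol
Product: 3 (2S,3R)-epoxy alcohol
Conditions: Ti(OiPr)4 (cat.), L-(+)-diisopropyl tartrate (cat.), tBuOOH, 4 Å molecular sieves, CH2Cl2, −20 °C
Reagents that add atoms: tert-butyl hydroperoxide CC(C)(C)OO
Why: Sharpless asymmetric epoxidation, in which the L-(+)-tartrate complex should deliver oxygen to the face that gives the (2S,3R) alcohol (the sense known for Z-2-alken-1-ols), while the cis relation of CH2OH and the C3 methyl follows from the Z-alkene.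

Step 3
Reactants: 3 (2S,3R)-epoxy alcohol
Product: 4 (2R,3R)-2,3-dimethyloxirane-2-carboxylic acid
Conditions: RuCl3 (cat.), NaIO4, MeCN/EtOAc/H2O, rt
Reagents that add atoms: sodium periodate [Na+].[O-]I(=O)(=O)=O
Why: Ruthenium tetroxide oxidation of the primary alcohol to the acid should leave the epoxide intact; the descriptor at C2 changes only through CIP priorities.

Step 4
Reactants: 5 (2S,5S)-2-tert-butyl-5-methyl-1,3-dioxolan-4-one; 6 allyl bromide
Product: 7 (2S,5R)-5-allyl dioxolanone
Conditions: LiN(iPr)2, THF, −78 °C; then 6, −78 → −30 °C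
Reagents that add atoms: none
Why: Enolate alkylation of the lactic acid acetal (self-regeneration of the stereocentre) should bring the allyl group in trans to the tert-butyl group and so set quaternary C10 as R.

Step 5
Reactants: 7 (2S,5R)-5-allyl dioxolanone
Product: 8 hydroxy thioester
Conditions: Me3Al, Me3SiCH2CH2SH, CH2Cl2, 0 °C → rt
Reagents that add atoms: 2-(trimethylsilyl)ethanethiol C[Si](C)(C)CCS
Why: Transfer of thiolate from the dimethylaluminium thiolate to the lactone carbonyl (ester-to-thioester conversion) should open the dioxolanone with loss of pivalaldehyde and install the masked thioacid at C1 without touching C10.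

Step 6
Reactants: 8 hydroxy thioester
Product: 9 triethylsilyl ether
Conditions: Et3SiOTf, 2,6-lutidine, CH2Cl2, −78 → 0 °C
Reagents that add atoms: triethylsilyl triflate CC[Si](CC)(CC)OS(=O)(=O)C(F)(F)F
Why: Silylation of the tertiary alcohol with a silyl triflate should prevent β-elimination and retro-aldol cleavage of the aldehyde made next.

Step 7
Reactants: 9 triethylsilyl ether
Product: 10 aldehyde
Conditions: O3, CH2Cl2, −78 °C; then PPh3
Reagents that add atoms: ozone [O-][O+]=O
Why: Ozonolysis with reductive work-up should cleave only the terminal alkene, the thioester and silyl groups being inert at −78 °C.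

Step 8
Reactants: 11 (Z)-3-methylpent-2-en-4-yn-1-ol
Product: 13 C-silylated enynol, via bis-silyl ether 12 (not isolated)
Conditions: EtMgBr (2.2 equiv), THF, 0 °C → rt; Me3SiCl; then aq. H2SO4 work-up
Reagents that add atoms: chlorotrimethylsilane C[Si](C)(C)Cl
Why: Silylation of the O,C-dimagnesium derivative followed by acidic cleavage of the O-silyl group should block the terminal alkyne so that it does not compete in step 10.

Step 9
Reactants: 13 C-silylated enynol
Product: 14 (Z)-enynal
Conditions: MnO2, CH2Cl2, 0 °C, dark
Reagents that add atoms: none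
Why: Allylic oxidation with MnO2 is mild enough that the Z-enal should not isomerize.

Step 10
Reactants: 14 (Z)-enynal; 15 methyl propiolate
Product: 16 (S)-propargylic alcohol
Conditions: Me2Zn, (R,R)-ProPhenol (20 mol %), Ph3P=O (40 mol %), toluene, 0 °C
Reagents that add atoms: none
Why: Catalytic asymmetric alkynylation by the dinuclear zinc–ProPhenol complex should add the zinc propiolate to the Re face of the enal and set C6 as S.

Step 11
Reactants: 16 (S)-propargylic alcohol
Product: 17 silyl ether
Conditions: tBuMe2SiOTf, 2,6-lutidine, CH2Cl2, −78 °C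
Reagents that add atoms: tert-butyldimethylsilyl triflate CC(C)(C)[Si](C)(C)OS(=O)(=O)C(F)(F)F
Why: Silylation under non-basic conditions should protect C6–OH without isomerizing the γ-hydroxy ynoate.

Step 12
Reactants: 17 silyl ether
Product: 19 2-(hydroxymethyl) enoate, via vinylalane 18 (not isolated)
Conditions: iBu2AlH, N-methylmorpholine N-oxide, THF, 0 °C; then (CH2O)n, 0 °C → rt
Reagents that add atoms: formaldehyde (as paraformaldehyde) C=O
Why: Conjugate syn-hydroalumination of the ynoate should give the α-aluminio acrylate, which adds to formaldehyde (vinylalumination) so that H and CH2OH end up cis; the silylalkyne and the silyl ether are inert.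

Step 13
Reactants: 19 2-(hydroxymethyl) enoate
Product: 20 allylic bromide
Conditions: CBr4, PPh3, 2,6-lutidine, CH2Cl2, 0 °C
Reagents that add atoms: carbon tetrabromide BrC(Br)(Br)Br
Why: Appel bromination of the primary allylic alcohol; the double-bond geometry of 20 does not matter because the allylchromium of step 14 equilibrates.

Step 14
Reactants: 10 aldehyde; 20 allylic bromide
Product: 23 trans-methylenelactone, via silyl ether 21 (not isolated), via hydroxy ester 22 (not isolated)
Conditions: CrCl2 (10 mol %), chiral 1,8-bis(oxazolinyl)carbazole ligand (12 mol %), Mn, Me3SiCl, THF, rt; aq. HCl work-up; then TsOH·H2O (cat.), CH2Cl2, rt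
Reagents that add atoms: none
Why: Chromium-catalysed asymmetric Nozaki–Hiyama–Kishi-type 2-(alkoxycarbonyl)allylation followed by lactonization: the allylchromium should add through a chair transition state with C6 equatorial (anti adduct, hence trans-lactone and C7 R), the ligand directs attack to the Re face of the aldehyde (C8 S), and acid closes the lactone on the methyl ester because the thioester next to quaternary C10 is hindered.

Step 15
Reactants: 23 trans-methylenelactone
Product: 24 diol
Conditions: HF·pyridine, pyridine, THF, 0 °C → rt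
Reagents that add atoms: none
Why: Acidic fluoride should cleave both silyl ethers while the carbon-bound trimethylsilyl groups of the alkyne and of the thioester, which need basic fluoride, stay.

Step 16
Reactants: 24 diol; 4 (2R,3R)-2,3-dimethyloxirane-2-carboxylic acid
Product: 25 epoxyangelate
Conditions: 2,4,6-Cl3C6H2COCl, Et3N, THF; then 24, DMAP, toluene, rt
Reagents that add atoms: none
Why: Yamaguchi esterification should acylate the secondary C6–OH with retention, the tertiary C10–OH being too hindered; acylating C6–O before the C3 ketone exists prevents later hemiketal and furan formation.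

Step 17
Reactants: 25 epoxyangelate
Product: 26 bromoalkyne
Conditions: N-bromosuccinimide, AgNO3 (10 mol %), acetone, rt, dark
Reagents that add atoms: N-bromosuccinimide O=C1CCC(=O)N1Br
Why: Silver-catalysed bromodesilylation of the alkynylsilane should give the 1-bromoalkyne directly.

Step 18
Reactants: 26 bromoalkyne
Product: 27 bromomethyl ketone
Conditions: Ph3PAuNTf2 (5 mol %), H2O (3 equiv), 1,4-dioxane, rt
Reagents that add atoms: water O
Why: Gold-catalysed hydration of a 1-haloalkyne places oxygen on the carbon remote from bromine and should give the (Z)-configured bromomethyl enone at C2/C3.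

Step 19
Reactants: 27 bromomethyl ketone
Product: 29 eleven-membered thiolactone, via thiocarboxylate 28 (not isolated)
Conditions: (Me2N)3S+ Me3SiF2− (TASF), DMF/THF, 0 °C, slow addition, 1 mM
Reagents that add atoms: none
Why: Fluoride-induced β-elimination of the 2-(trimethylsilyl)ethyl group unmasks the thiocarboxylate, which should close the ring by SN2 displacement at the very reactive bromomethyl ketone under high dilution, faster than this soft, weakly basic anion adds to the methylenelactone.

Step 20
Reactants: 29 eleven-membered thiolactone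
Product: 32 target CNP0258430.3, via thiirane 30 (not isolated), via diketone 31 (not isolated)
Conditions: PPh3, LiBr, iPr2NEt, MeCN, 50 °C; aq. NH4Cl work-up; then pyridinium p-toluenesulfonate (cat.), benzene, 40 °C
Reagents that add atoms: none
Why: Soft enolization at C2, the only acidic C–H (between sulfur and the C3 ketone), gives an enolate that adds to the thioester carbonyl C1 to form a thiirane alkoxide; PPh3 removes the sulfur and the C1–C2 bond remains, contracting the eleven-membered thiolactone to the ten-membered 1,3-diketone. This is the thioester variant of the Eschenmoser sulfide contraction (alkylative coupling and sulfur extrusion to β-dicarbonyls), a reaction type known also for ring contraction to ten-membered rings. The carbocycle closes by ring contraction (3-exo-trig addition, then extrusion), and the furanone closes by 5-exo-trig addition of the C10 hydroxyl to the C3 carbonyl followed by acid-catalysed loss of water. No stereocentre is created, since C1 and C2 of the thiirane become sp2 again and quaternary C10 cannot epimerize. The step needs C-acylation at C2 only, secured because C1 has no α-hydrogen and the sulfur tether holds C1 and C2 in a 1,3-relation. The furanone regiochemistry is fixed because the hydroxyl can reach only C3 in a five-membered mode.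

**Compound list**

1 | angelic acid, (2Z)-2-methylbut-2-enoic acid | C/C=C(C)\C(=O)O | starting material
2 | (2Z)-2-methylbut-2-en-1-ol | C/C=C(C)\CO | intermediate
3 | [(2S,3R)-2,3-dimethyloxiran-2-yl]methanol | OC[C@]1(C)O[C@@H]1C | intermediate
4 | (2R,3R)-2,3-dimethyloxirane-2-carboxylic acid | OC(=O)[C@]1(C)O[C@@H]1C | intermediate
5 | (2S,5S)-2-tert-butyl-5-methyl-1,3-dioxolan-4-one (cis acetal of (S)-lactic acid) | C[C@@H]1O[C@H](C(C)(C)C)OC1=O | starting material
6 | allyl bromide | C=CCBr | starting material
7 | (2S,5R)-2-tert-butyl-5-methyl-5-(prop-2-en-1-yl)-1,3-dioxolan-4-one | C[C@]1(CC=C)O[C@H](C(C)(C)C)OC1=O | intermediate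
8 | S-[2-(trimethylsilyl)ethyl] (2R)-2-hydroxy-2-methylpent-4-enethioate | C=CC[C@@](C)(O)C(=O)SCC[Si](C)(C)C | intermediate
9 | S-[2-(trimethylsilyl)ethyl] (2R)-2-methyl-2-[(triethylsilyl)oxy]pent-4-enethioate | C=CC[C@@](C)(O[Si](CC)(CC)CC)C(=O)SCC[Si](C)(C)C | intermediate
10 | S-[2-(trimethylsilyl)ethyl] (2R)-2-methyl-4-oxo-2-[(triethylsilyl)oxy]butanethioate (C8 aldehyde, C10 R) | O=CC[C@@](C)(O[Si](CC)(CC)CC)C(=O)SCC[Si](C)(C)C | intermediate
11 | (2Z)-3-methylpent-2-en-4-yn-1-ol | C#C/C(C)=C\CO | starting material
12 | trimethyl{[(2Z)-3-methyl-5-(trimethylsilyl)pent-2-en-4-yn-1-yl]oxy}silane | C[Si](C)(C)C#C/C(C)=C\CO[Si](C)(C)C | intermediate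
13 | (2Z)-3-methyl-5-(trimethylsilyl)pent-2-en-4-yn-1-ol | C[Si](C)(C)C#C/C(C)=C\CO | intermediate
14 | (2Z)-3-methyl-5-(trimethylsilyl)pent-2-en-4-ynal | C[Si](C)(C)C#C/C(C)=C\C=O | intermediate
15 | methyl propiolate | C#CC(=O)OC | starting material
16 | methyl (4S,5Z)-4-hydroxy-6-methyl-8-(trimethylsilyl)oct-5-ene-2,7-diynoate | COC(=O)C#C[C@@H](O)/C=C(C)\C#C[Si](C)(C)C | intermediate
17 | methyl (4S,5Z)-4-[(tert-butyldimethylsilyl)oxy]-6-methyl-8-(trimethylsilyl)oct-5-ene-2,7-diynoate | COC(=O)C#C[C@@H](O[Si](C)(C)C(C)(C)C)/C=C(C)\C#C[Si](C)(C)C | intermediate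
18 | methyl (4S,5Z)-4-[(tert-butyldimethylsilyl)oxy]-2-(diisobutylalumanyl)-6-methyl-8-(trimethylsilyl)octa-2,5-dien-7-ynoate (Al cis to H-3) | COC(=O)/C([Al](CC(C)C)CC(C)C)=C\[C@@H](O[Si](C)(C)C(C)(C)C)/C=C(C)\C#C[Si](C)(C)C | intermediate
19 | methyl (2Z,4S,5Z)-4-[(tert-butyldimethylsilyl)oxy]-2-(hydroxymethyl)-6-methyl-8-(trimethylsilyl)octa-2,5-dien-7-ynoate | COC(=O)/C(CO)=C\[C@@H](O[Si](C)(C)C(C)(C)C)/C=C(C)\C#C[Si](C)(C)C | intermediate
20 | methyl (2E,4S,5Z)-2-(bromomethyl)-4-[(tert-butyldimethylsilyl)oxy]-6-methyl-8-(trimethylsilyl)octa-2,5-dien-7-ynoate | COC(=O)/C(CBr)=C\[C@@H](O[Si](C)(C)C(C)(C)C)/C=C(C)\C#C[Si](C)(C)C | intermediate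
21 | anti adduct as C8 O-trimethylsilyl ether: C12 methyl ester, 6-OTBS, 10-OTES, C1 thioester; C6, C7, C8, C10 arranged as in the target | COC(=O)C(=C)[C@H]([C@@H](O[Si](C)(C)C)C[C@@](C)(O[Si](CC)(CC)CC)C(=O)SCC[Si](C)(C)C)[C@@H](O[Si](C)(C)C(C)(C)C)/C=C(C)\C#C[Si](C)(C)C | intermediate
22 | anti adduct with free C8–OH (C12 methyl ester, 6-OTBS, 10-OTES); centres as in the target | COC(=O)C(=C)[C@H]([C@@H](O)C[C@@](C)(O[Si](CC)(CC)CC)C(=O)SCC[Si](C)(C)C)[C@@H](O[Si](C)(C)C(C)(C)C)/C=C(C)\C#C[Si](C)(C)C | intermediate
23 | S-[2-(trimethylsilyl)ethyl] (2R)-3-{(2S,3R)-3-[(1S,2Z)-1-[(tert-butyldimethylsilyl)oxy]-3-methyl-5-(trimethylsilyl)pent-2-en-4-yn-1-yl]-4-methylidene-5-oxooxolan-2-yl}-2-methyl-2-[(triethylsilyl)oxy]propanethioate (trans-8,12-lactone) | C=C1C(=O)O[C@@H](C[C@@](C)(O[Si](CC)(CC)CC)C(=O)SCC[Si](C)(C)C)[C@@H]1[C@@H](O[Si](C)(C)C(C)(C)C)/C=C(C)\C#C[Si](C)(C)C | intermediate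
24 | diol of 23: free C6–OH and C10–OH, trans-8,12-lactone, silylalkyne and thioester kept; centres as in the target | C=C1C(=O)O[C@@H](C[C@@](C)(O)C(=O)SCC[Si](C)(C)C)[C@@H]1[C@@H](O)/C=C(C)\C#C[Si](C)(C)C | intermediate
25 | C6 ester of 24 with acid 4 (epoxyangelate), free C10–OH; centres as in the target | C=C1C(=O)O[C@@H](C[C@@](C)(O)C(=O)SCC[Si](C)(C)C)[C@@H]1[C@@H](OC(=O)[C@]2(C)O[C@@H]2C)/C=C(C)\C#C[Si](C)(C)C | intermediate
26 | 1-bromoalkyne from 25 (Br on C2) | C=C1C(=O)O[C@@H](C[C@@](C)(O)C(=O)SCC[Si](C)(C)C)[C@@H]1[C@@H](OC(=O)[C@]2(C)O[C@@H]2C)/C=C(C)\C#CBr | intermediate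
27 | bromomethyl ketone: C3 ketone, C2H2Br, (4Z)-enone, 6-O-epoxyangelate, 10-OH, C1 thioester | C=C1C(=O)O[C@@H](C[C@@](C)(O)C(=O)SCC[Si](C)(C)C)[C@@H]1[C@@H](OC(=O)[C@]2(C)O[C@@H]2C)/C=C(C)\C(=O)CBr | intermediate
28 | C1 thiocarboxylate of 27 (drawn as the thioacid) | C=C1C(=O)O[C@@H](C[C@@](C)(O)C(=O)S)[C@@H]1[C@@H](OC(=O)[C@]2(C)O[C@@H]2C)/C=C(C)\C(=O)CBr | intermediate
29 | eleven-membered thiolactone C1(=O)–S–C2H2–C3(=O), (4Z), 6-O-epoxyangelate, 10-OH, trans-8,12-lactone; 6S,7R,8S,10R | C=C1C(=O)O[C@H]2C[C@@](C)(O)C(=O)SCC(=O)/C(C)=C\[C@H](OC(=O)[C@]3(C)O[C@@H]3C)[C@H]12 | intermediate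
30 | thiirane across C1–C2 in the ten-membered ring (alkoxide drawn as the alcohol; C1 and C2 transient, undefined) | C=C1C(=O)O[C@H]2C[C@@](C)(O)C3(O)SC3C(=O)/C(C)=C\[C@H](OC(=O)[C@]4(C)O[C@@H]4C)[C@H]12 | intermediate
31 | ten-membered 1,3-diketone (C1 and C3 ketones, C2H2), 10-OH, otherwise as 29 | C=C1C(=O)O[C@H]2C[C@@](C)(O)C(=O)CC(=O)/C(C)=C\[C@H](OC(=O)[C@]3(C)O[C@@H]3C)[C@H]12 | intermediate
32 | CNP0258430.3: (4Z,6S,7R,8S,10R) furanone 8,12-lactone 6-[(2R,3R)-2,3-dimethyloxirane-2-carboxylate] | C=C1C(=O)O[C@H]2C[C@@]3(C)OC(=CC3=O)/C(C)=C\[C@H](OC(=O)[C@]3(C)O[C@@H]3C)[C@H]12 | target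

**Step count and risks**

Total step count: 20. Longest linear sequence: 13 steps (steps 8 to 20, from enynol 11).

The steps most likely to fail are 20, 19 and 14, in that order.

In step 20 the enolate may not close onto the thioester in the strained ring, the thioester may be cleaved instead, or the phosphine may add to the methylenelactone and isomerize the Z-enone. The fallback forms the same C1–C2 bond without sulfur. It sets out from epoxyangelate 25: gold-catalysed hydration of the silylalkyne (Ph3PAuNTf2, H2O, dioxane), with loss of the C-silyl group, should give methyl ketone F1. LiN(SiMe3)2 (2.2 equiv, THF, −78 °C, high dilution) then effects a Dieckmann-type Claisen condensation of the C2 enolate onto the thioester. The route is rejoined at diketone 31, which is dehydrated to 32 with acid as in step 20.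

In step 19 the liberated thiocarboxylate may oligomerize, add to the methylenelactone, or the bromoketone may decompose under basic fluoride. The fallback avoids any free sulfur nucleophile. It sets out from bromomethyl ketone 27: SmI2 (2.2 equiv, THF, −78 °C, high dilution) should generate the samarium enolate at C2, which attacks the thioester carbon C1 in a Reformatsky-type acylation and expels the thiolate. The route is rejoined at diketone 31; this fallback makes no new compound (F0).

In step 14 the δ-silyloxy group may be lost by 1,4-elimination from the allylchromium, or the facial control may be poor. The fallback replaces the chromium reagent by an allylboronate. It sets out from vinylalane 18, which is trapped with ICH2B(pin) in place of formaldehyde to give allylboronate F2 with the double-bond geometry retained. Heating F2 with aldehyde 10 in toluene should give the anti adduct through a closed chair transition state, with approach anti to the alkenyl group of the C6 stereocentre. Hydrolysis of the borate and TsOH-catalysed lactonization rejoin the route at lactone 23.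

**Further compounds**

F1 | step 20 | methyl ketone from 25 (C3 ketone, C2H3; thioester, epoxyangelate and lactone as in 25) | C=C1C(=O)O[C@@H](C[C@@](C)(O)C(=O)SCC[Si](C)(C)C)[C@@H]1[C@@H](OC(=O)[C@]2(C)O[C@@H]2C)/C=C(C)\C(C)=O
F0 | step 19 | none | none
F2 | step 14 | methyl (2Z,4S,5Z)-4-[(tert-butyldimethylsilyl)oxy]-6-methyl-2-[(4,4,5,5-tetramethyl-1,3,2-dioxaborolan-2-yl)methyl]-8-(trimethylsilyl)octa-2,5-dien-7-ynoate | COC(=O)/C(CB1OC(C)(C)C(C)(C)O1)=C\[C@@H](O[Si](C)(C)C(C)(C)C)/C=C(C)\C#C[Si](C)(C)C
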